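The benzo ring (C3a–C4–C5–C6–C7–C7a) is built last, around a finished trans-dihydrofuran. Because O1 on C7a and the methoxy group on C7 are neighbours, they map onto the enol-ether carbon and the carbene carbon of a dihydrofuranyl methoxycarbene chromium complex. Its Dötz (3+2+1) benzannulation with a silyl-protected (E)-pentenynol joins carbene, terminal alkyne and one CO, forming C6–C7, C4–C5 and C3a–C4, placing the side chain on C5 and leaving a C4 hydroxyl that is later excised. The precursor is the enantiopure (2S,3S)-2-(3,4-dimethoxyphenyl)-3-methyl-2,3-dihydrofuran-5-yl carbene complex; its stereodiad comes from an anti-selective propargylation and is not touched by the annulation.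

Key step: step 6

Remark: the sense of chirality transfer in step 2 is taken as anti-SN2′ oxidative addition, stereoretentive Pd-to-Zn transmetalation and syn-SE2′ addition, which makes (R)-but-3-yn-2-ol the required enantiomer; compound 10 is assumed to be purchasable as the pure (E)-isomer.

Step 1
Reactants: 1 (R)-but-3-yn-2-ol
Product: 2 (R)-but-3-yn-2-yl methanesulfonate
Conditions: MsCl, Et3N, CH2Cl2, −78 to 0 °C
Reagents that add atoms: methanesulfonyl chloride, CS(=O)(=O)Cl
Why: O-Sulfonylation (mesylation) of the secondary propargylic alcohol takes place at oxygen only, so the C–O stereocentre is carried over with retention as the (R)-mesylate.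

Step 2
Reactants: 2 (R)-but-3-yn-2-yl methanesulfonate; 3 3,4-dimethoxybenzaldehyde
Product: 5 (1S,2S)-1-(3,4-dimethoxyphenyl)-2-methylbut-3-yn-1-ol, via allenylzinc 4 (not isolated)
Conditions: Pd(OAc)2 (5 mol %), PPh3 (5 mol %), Et2Zn (3 equiv), THF, −78 to −20 °C; aq NH4Cl
Reagents that add atoms: none
Why: Marshall propargylation (Pd/Zn umpolung of a propargylic mesylate), in which Pd(0) opens 2 by anti-SN2′ to an allenylpalladium, Et2Zn transmetalates it with retention to the configurationally defined allenylzinc 4, and syn-SE2′ addition to the aldehyde through a closed six-membered transition state sets the methyl-bearing centre from the axial chirality of 4 and the carbinol centre (anti) by keeping the aryl group away from the allenyl methyl group, the minor syn isomer being removable by chromatography.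

Step 3
Reactants: 5 (1S,2S)-1-(3,4-dimethoxyphenyl)-2-methylbut-3-yn-1-ol
Product: 6 (2S,3S)-2-(3,4-dimethoxyphenyl)-3-methyl-2,3-dihydrofuran
Conditions: Et3N·Mo(CO)5 [from Mo(CO)6 (25 mol %), Et3N, Et2O, hν 350 nm], rt
Reagents that add atoms: none
Why: Metal-vinylidene endo-cycloisomerisation of a but-3-yn-1-ol, in which the terminal alkyne rearranges on the Mo(CO)5 fragment to a vinylidene, the hydroxyl adds to its electrophilic carbon and protodemetalation releases the 2,3-dihydrofuran, a known conversion for 1-aryl- and 2-substituted homopropargylic alcohols that leaves both stereocentres untouched.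

Step 4
Reactants: 6 (2S,3S)-2-(3,4-dimethoxyphenyl)-3-methyl-2,3-dihydrofuran
Product: 9 pentacarbonyl{[(2S,3S)-2-(3,4-dimethoxyphenyl)-3-methyl-2,3-dihydrofuran-5-yl](methoxy)methylidene}chromium, via vinyllithium 7 (not isolated), via lithium acylchromate 8 (not isolated)
Conditions: t-BuLi, THF, −78 to 0 °C; Cr(CO)6, Et2O, 0 °C to rt; then MeOTf, CH2Cl2, 0 °C
Reagents that add atoms: chromium hexacarbonyl, O=C=[Cr](=C=O)(=C=O)(=C=O)(=C=O)=C=O; methyl trifluoromethanesulfonate, COS(=O)(=O)C(F)(F)F
Why: α-Lithiation of a cyclic enol ether at its sp2 C–H next to oxygen (as practised on 2,3-dihydrofuran and glycals) followed by the Fischer carbene synthesis, in which the vinyllithium adds to a CO ligand of Cr(CO)6 and the resulting acylchromate is O-methylated by the hard electrophile MeOTf, while the tertiary benzylic C2–H, deactivated by the electron-rich aryl ring, is expected to be the slower site of deprotonation.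

Step 5
Reactants: 10 (E)-pent-2-en-4-yn-1-ol
Product: 11 tert-butyl(dimethyl){[(2E)-pent-2-en-4-yn-1-yl]oxy}silane
Conditions: TBSCl, imidazole, CH2Cl2, 0 °C to rt
Reagents that add atoms: tert-butyldimethylsilyl chloride, CC(C)(C)[Si](C)(C)Cl
Why: Imidazole-mediated O-silylation of a primary alcohol, which leaves the conjugated enyne untouched.

Step 6
Reactants: 9 pentacarbonyl{[(2S,3S)-2-(3,4-dimethoxyphenyl)-3-methyl-2,3-dihydrofuran-5-yl](methoxy)methylidene}chromium; 11 tert-butyl(dimethyl){[(2E)-pent-2-en-4-yn-1-yl]oxy}silane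
Product: 13 (2S,3S)-5-[(E)-3-{[tert-butyl(dimethyl)silyl]oxy}prop-1-en-1-yl]-2-(3,4-dimethoxyphenyl)-7-methoxy-3-methyl-2,3-dihydro-1-benzofuran-4-ol, via tricarbonylchromium arene complex 12 (not isolated)
Conditions: 11 (2 equiv), degassed THF (0.05 M), 50 °C, Ar; then air, EtOAc, rt
Reagents that add atoms: none
Why: Loss of one CO from 9 opens a site at which the terminal alkyne binds and inserts into the Cr=C bond with its CH terminus joined to the former carbene carbon, and CO insertion into the new vinylcarbene gives a chromium-bound dienylketene. The benzene ring is closed by 6π-electrocyclisation of that ketene between the ketene carbon and the dihydrofuran C4 (the enol ether β-carbon), and tautomerisation of the cyclohexadienone gives the Cr(CO)3-complexed 4-methoxyphenol 12, from which air exposure releases 13. The closest known reaction type is the Dötz benzannulation of cyclic α-alkoxyalkenyl (dihydropyranyl, glycal-derived) methoxycarbene chromium complexes and of alkenyl carbene complexes with conjugated enynes. No stereocentre is formed, and C2 and C3 are sp3 carbons outside the reacting array under neutral conditions, so the trans stereodiad is carried through. The step needs regioselective insertion (chain on C5, H on C6), which the large steric difference between H and the alkenyl group of a terminal alkyne secures by placing the larger group next to the CO-derived carbon, and chemoselectivity for the alkyne over the 1,2-disubstituted alkene, which follows from the much stronger binding of alkynes to the unsaturated chromium centre; the ring-fixed cis relationship of carbene carbon and C4–H favours phenol formation over cyclobutenone or furan by-products.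

Step 7
Reactants: 13 (2S,3S)-5-[(E)-3-{[tert-butyl(dimethyl)silyl]oxy}prop-1-en-1-yl]-2-(3,4-dimethoxyphenyl)-7-methoxy-3-methyl-2,3-dihydro-1-benzofuran-4-ol
Product: 14 (2S,3S)-5-[(E)-3-{[tert-butyl(dimethyl)silyl]oxy}prop-1-en-1-yl]-2-(3,4-dimethoxyphenyl)-7-methoxy-3-methyl-2,3-dihydro-1-benzofuran-4-yl trifluoromethanesulfonate
Conditions: Tf2O, pyridine, CH2Cl2, −20 to 0 °C
Reagents that add atoms: trifluoromethanesulfonic anhydride, O=S(=O)(OS(=O)(=O)C(F)(F)F)C(F)(F)F
Why: O-Triflation of a phenol with Tf2O and pyridine (aryl triflate formation), to which the primary silyl ether, the alkene and the aryl ethers are inert at low temperature.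

Step 8
Reactants: 14 (2S,3S)-5-[(E)-3-{[tert-butyl(dimethyl)silyl]oxy}prop-1-en-1-yl]-2-(3,4-dimethoxyphenyl)-7-methoxy-3-methyl-2,3-dihydro-1-benzofuran-4-yl trifluoromethanesulfonate
Product: 15 tert-butyl({(2E)-3-[(2S,3S)-2-(3,4-dimethoxyphenyl)-7-methoxy-3-methyl-2,3-dihydro-1-benzofuran-5-yl]prop-2-en-1-yl}oxy)dimethylsilane
Conditions: Pd(OAc)2 (5 mol %), dppf (10 mol %), HCO2H, Et3N, DMF, 70 °C
Reagents that add atoms: none
Why: Palladium-catalysed transfer hydrogenolysis of an aryl triflate with formate, in which oxidative addition into the C4–O bond, formate exchange, decarboxylation to an arylpalladium hydride and reductive elimination give C4–H, while the allylic silyl ether cannot ionise to a π-allyl complex and the disubstituted alkene is not reduced under these conditions.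

Step 9
Reactants: 15 tert-butyl({(2E)-3-[(2S,3S)-2-(3,4-dimethoxyphenyl)-7-methoxy-3-methyl-2,3-dihydro-1-benzofuran-5-yl]prop-2-en-1-yl}oxy)dimethylsilane
Product: 16 (2E)-3-[(2S,3S)-2-(3,4-dimethoxyphenyl)-7-methoxy-3-methyl-2,3-dihydro-1-benzofuran-5-yl]prop-2-en-1-ol
Conditions: TBAF, THF, 0 °C to rt; aq NH4Cl
Reagents that add atoms: none
Why: Fluoride-mediated cleavage of the Si–O bond (silyl ether deprotection) releases the primary allylic alcohol without affecting the aryl ethers, the (E)-alkene or the two stereocentres.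

Compound list
1 | (R)-but-3-yn-2-ol | C[C@@H](O)C#C | starting material
2 | (R)-but-3-yn-2-yl methanesulfonate | C[C@@H](OS(C)(=O)=O)C#C | intermediate
3 | 3,4-dimethoxybenzaldehyde | COc1ccc(C=O)cc1OC | starting material
4 | ethyl[(P)-buta-1,2-dien-1-yl]zinc (P axial chirality, not encoded in the SMILES) | CC=C=C[Zn]CC | intermediate
5 | (1S,2S)-1-(3,4-dimethoxyphenyl)-2-methylbut-3-yn-1-ol (anti) | COc1ccc([C@@H](O)[C@@H](C)C#C)cc1OC | intermediate
6 | (2S,3S)-2-(3,4-dimethoxyphenyl)-3-methyl-2,3-dihydrofuran (trans) | COc1ccc([C@H]2OC=C[C@@H]2C)cc1OC | intermediate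
7 | [(2S,3S)-2-(3,4-dimethoxyphenyl)-3-methyl-2,3-dihydrofuran-5-yl]lithium | COc1ccc([C@H]2OC([Li])=C[C@@H]2C)cc1OC | intermediate
8 | lithium pentacarbonyl{[(2S,3S)-2-(3,4-dimethoxyphenyl)-3-methyl-2,3-dihydrofuran-5-yl]carbonyl}chromate | COc1ccc([C@H]2OC(C([O-])=[Cr](=C=O)(=C=O)(=C=O)(=C=O)=C=O)=C[C@@H]2C)cc1OC.[Li+] | intermediate
9 | pentacarbonyl{[(2S,3S)-2-(3,4-dimethoxyphenyl)-3-methyl-2,3-dihydrofuran-5-yl](methoxy)methylidene}chromium | COc1ccc([C@H]2OC(C(OC)=[Cr](=C=O)(=C=O)(=C=O)(=C=O)=C=O)=C[C@@H]2C)cc1OC | intermediate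
10 | (E)-pent-2-en-4-yn-1-ol | C#C/C=C/CO | starting material
11 | tert-butyl(dimethyl){[(2E)-pent-2-en-4-yn-1-yl]oxy}silane | C#C/C=C/CO[Si](C)(C)C(C)(C)C | intermediate
12 | tricarbonyl(η6-arene)chromium complex of phenol 13, Cr on the new benzo ring (written as two fragments) | COc1ccc([C@H]2Oc3c(OC)cc(/C=C/CO[Si](C)(C)C(C)(C)C)c(O)c3[C@@H]2C)cc1OC.[Cr](=C=O)(=C=O)=C=O | intermediate
13 | (2S,3S)-5-[(E)-3-{[tert-butyl(dimethyl)silyl]oxy}prop-1-en-1-yl]-2-(3,4-dimethoxyphenyl)-7-methoxy-3-methyl-2,3-dihydro-1-benzofuran-4-ol | COc1ccc([C@H]2Oc3c(OC)cc(/C=C/CO[Si](C)(C)C(C)(C)C)c(O)c3[C@@H]2C)cc1OC | intermediate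
14 | (2S,3S)-5-[(E)-3-{[tert-butyl(dimethyl)silyl]oxy}prop-1-en-1-yl]-2-(3,4-dimethoxyphenyl)-7-methoxy-3-methyl-2,3-dihydro-1-benzofuran-4-yl trifluoromethanesulfonate | COc1ccc([C@H]2Oc3c(OC)cc(/C=C/CO[Si](C)(C)C(C)(C)C)c(OS(=O)(=O)C(F)(F)F)c3[C@@H]2C)cc1OC | intermediate
15 | tert-butyl({(2E)-3-[(2S,3S)-2-(3,4-dimethoxyphenyl)-7-methoxy-3-methyl-2,3-dihydro-1-benzofuran-5-yl]prop-2-en-1-yl}oxy)dimethylsilane | COc1ccc([C@H]2Oc3c(OC)cc(/C=C/CO[Si](C)(C)C(C)(C)C)cc3[C@@H]2C)cc1OC | intermediate
16 | (2E)-3-[(2S,3S)-2-(3,4-dimethoxyphenyl)-7-methoxy-3-methyl-2,3-dihydro-1-benzofuran-5-yl]prop-2-en-1-ol (CNP0330626.1) | COc1ccc([C@H]2Oc3c(OC)cc(/C=C/CO)cc3[C@@H]2C)cc1OC | target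

Total step count: 9. Longest linear sequence: 8 steps (steps 1–4 and 6–9, from 1 to 16); step 5 is a one-step side branch.

Steps most likely to fail

1. Step 6 (key step). The conjugated terminal enyne may oligomerise or insert more than once at the unsaturated chromium centre, or the dienylketene may be diverted before ring closure. The electron-rich hydroquinone monoether may also oxidise during demetalation. The fallback sets out from 9 and returns at 16; it no longer carries the side chain through the annulation but only a masked formyl group. Carbene complex 9 would be heated in THF at 50 °C with commercial 3,3-diethoxyprop-1-yne, a non-conjugated terminal alkyne. This should give the tricarbonylchromium complex of the acetal phenol F1 and, after air exposure, (2S,3S)-5-(diethoxymethyl)-2-(3,4-dimethoxyphenyl)-7-methoxy-3-methyl-2,3-dihydro-1-benzofuran-4-ol F2. Triflation (Tf2O, pyridine, CH2Cl2) would give the corresponding C4 aryl triflate F3. Formate hydrogenolysis (Pd(OAc)2, dppf, HCO2H, Et3N, DMF) would give (2S,3S)-5-(diethoxymethyl)-2-(3,4-dimethoxyphenyl)-7-methoxy-3-methyl-2,3-dihydro-1-benzofuran F4. PPTS in wet acetone would then unmask (2S,3S)-2-(3,4-dimethoxyphenyl)-7-methoxy-3-methyl-2,3-dihydro-1-benzofuran-5-carbaldehyde F5. Horner–Wadsworth–Emmons olefination with triethyl phosphonoacetate and NaH in THF should give ethyl (2E)-3-[(2S,3S)-2-(3,4-dimethoxyphenyl)-7-methoxy-3-methyl-2,3-dihydro-1-benzofuran-5-yl]prop-2-enoate F6. DIBAL-H in CH2Cl2 at −78 °C would reduce the ester to 16.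

2. Step 4. Deprotonation at the benzylic C2–H, or ortho to a methoxy group of the aryl ring, may compete with C5–H lithiation. This would consume base, scramble C2 and lead to isomeric acylchromates. The fallback sets out from 5 and returns at 7. Alkynol 5 would be cyclised with stoichiometric Et3N·Mo(CO)5 in the presence of Bu3SnOTf and Et3N, so that the anionic cyclic alkenylmolybdenum intermediate of the cycloisomerisation is stannylated instead of protonated. This should give tributyl[(2S,3S)-2-(3,4-dimethoxyphenyl)-3-methyl-2,3-dihydrofuran-5-yl]stannane F7. Tin–lithium exchange with n-BuLi in THF at −78 °C, which is far faster than any C–H deprotonation, would then deliver 7 regiospecifically, and the route continues with Cr(CO)6 and MeOTf to 9.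

3. Step 2. Addition to the electron-rich aryl aldehyde may be slow enough for the allenylzinc to racemise and for the preference for the anti transition state to weaken, so that enantiomeric purity and anti selectivity erode. The fallback sets out from 3 and returns at 5; it replaces chirality transfer from an enantiopure mesylate by catalyst control. Aldehyde 3 would be treated in toluene at low temperature with an excess of racemic 2-(buta-1,2-dien-1-yl)-4,4,5,5-tetramethyl-1,3,2-dioxaborolane F8 and a catalytic amount of the BINOL-derived phosphoric acid TRIP. F8 would be prepared from racemic but-3-yn-2-yl methyl carbonate and bis(pinacolato)diboron under copper(I) alkoxide catalysis. The chiral Brønsted acid selects one enantiomer of the allenylboronate (kinetic resolution) and one aldehyde face in a closed six-membered transition state, which should give the anti alcohol 5. The (S)-catalyst is expected to direct the required Si-face attack by analogy with simple aryl aldehydes, and its antipode would be used if the sense proves opposite.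

Further compounds
F1 | step 6 | tricarbonyl(η6-arene)chromium complex of F2 (written as two fragments) | COc1ccc([C@H]2Oc3c(OC)cc(C(OCC)OCC)c(O)c3[C@@H]2C)cc1OC.[Cr](=C=O)(=C=O)=C=O
F2 | step 6 | (2S,3S)-5-(diethoxymethyl)-2-(3,4-dimethoxyphenyl)-7-methoxy-3-methyl-2,3-dihydro-1-benzofuran-4-ol | COc1ccc([C@H]2Oc3c(OC)cc(C(OCC)OCC)c(O)c3[C@@H]2C)cc1OC
F3 | step 6 | (2S,3S)-5-(diethoxymethyl)-2-(3,4-dimethoxyphenyl)-7-methoxy-3-methyl-2,3-dihydro-1-benzofuran-4-yl trifluoromethanesulfonate | COc1ccc([C@H]2Oc3c(OC)cc(C(OCC)OCC)c(OS(=O)(=O)C(F)(F)F)c3[C@@H]2C)cc1OC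
F4 | step 6 | (2S,3S)-5-(diethoxymethyl)-2-(3,4-dimethoxyphenyl)-7-methoxy-3-methyl-2,3-dihydro-1-benzofuran | COc1ccc([C@H]2Oc3c(OC)cc(C(OCC)OCC)cc3[C@@H]2C)cc1OC
F5 | step 6 | (2S,3S)-2-(3,4-dimethoxyphenyl)-7-methoxy-3-methyl-2,3-dihydro-1-benzofuran-5-carbaldehyde | COc1ccc([C@H]2Oc3c(OC)cc(C=O)cc3[C@@H]2C)cc1OC
F6 | step 6 | ethyl (2E)-3-[(2S,3S)-2-(3,4-dimethoxyphenyl)-7-methoxy-3-methyl-2,3-dihydro-1-benzofuran-5-yl]prop-2-enoate | COc1ccc([C@H]2Oc3c(OC)cc(/C=C/C(=O)OCC)cc3[C@@H]2C)cc1OC
F7 | step 4 | tributyl[(2S,3S)-2-(3,4-dimethoxyphenyl)-3-methyl-2,3-dihydrofuran-5-yl]stannane | COc1ccc([C@H]2OC([Sn](CCCC)(CCCC)CCCC)=C[C@@H]2C)cc1OC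
F8 | step 2 | racemic 2-(buta-1,2-dien-1-yl)-4,4,5,5-tetramethyl-1,3,2-dioxaborolane | CC=C=CB1OC(C)(C)C(C)(C)O1
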